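**Retrosynthetic overview**

1. The target comes from its bis-MOM ether by acid. That ether comes from a (2S)-2-aryl-6-geranyl-7-silyloxy-2,3,7,8-tetrahydro-6H-chromene-4,5-dione by C7 desilylation and oxidation, which aromatises ring A last.
2. Ring C is cut at C2–C3 and O1–C8a: an aldehyde–diene cycloaddition under a chiral Lewis acid from Ti(OiPr)4 and BINOL (tetravalent titanium), between the ring B aldehyde (supplying C2 and O1) and a 1-methoxy-3-silyloxy diene carried on the non-aromatic ring A.
3. The diene comes from a 2-acetyl-3-methoxy enone, made by bromination at C4a, Stork–Danheiser geranylation at C6 and Stille acetylation of the silylated methyl enol ether of dihydrophloroglucinol, itself from phloroglucinol.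
4. Feature: ring A (C4a, C5, C6, C7, C8, C8a) is a disguised cyclohexane-1,3,5-trione. While C7 is an sp3 carbinol the ring cannot aromatise and C6 is the only kinetic α′-enolate carbon for geranyl. The methyl enol ether that steers this enolate later serves as the leaving group on C8a, and O1 comes from the aldehyde oxygen, so no phenols need differentiating and 6- versus 8-geranyl is fixed covalently.
5. Ring order: ring B (purchased), ring A (non-aromatic, from phloroglucinol), ring C (key step), then aromatisation of ring A.

Key step: step 9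

Remark: in the cyclohexenone intermediates C1, C2, C3, C4, C5, C6 become C5, C4a, C8a, C8, C7, C6 of the flavanone. The two ring A stereocentres (C6, C7) are carried as a racemic, mainly trans pair, are left undefined in the SMILES, and vanish in step 11. A silyl group on the ring enol oxygen could shift between the ring oxygens, so a methyl enol ether is used there instead. "Geranyl" is (2E)-3,7-dimethylocta-2,6-dien-1-yl.

**Route**

Step 1
Reactants: 1 phloroglucinol
Product: 2 5-hydroxycyclohexane-1,3-dione (dihydrophloroglucinol)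
Conditions: H2 (3 atm), Rh/Al2O3 (5 wt % Rh), NaOH (1.0 equiv), H2O, rt; then HCl to pH 3, 0 °C
Reagents that add atoms: none
Why: Partial catalytic hydrogenation of the phenolate (the reaction type of the classical resorcinol to cyclohexane-1,3-dione reduction) should stop after one mole of H2 because the product is a vinylogous carboxylate that resists further reduction, and cold acidification limits dehydration to resorcinol.

Step 2
Reactants: 2 5-hydroxycyclohexane-1,3-dione
Product: 3 5-hydroxy-3-methoxycyclohex-2-en-1-one (racemic)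
Conditions: TMSCHN2 (1.1 equiv), MeOH/PhMe 1:4, 0 °C → rt
Reagents that add atoms: trimethylsilyldiazomethane, C[Si](C)(C)C=[N+]=[N-]
Why: Diazoalkane O-methylation of the acidic enol gives the vinylogous methyl ester under neutral conditions (no acid that would dehydrate the β-hydroxy dione), and since the two carbonyl groups of 2 are enantiotopic only one racemic enol ether can form.

Step 3
Reactants: 3 5-hydroxy-3-methoxycyclohex-2-en-1-one
Product: 4 5-(tert-butyldimethylsilyloxy)-3-methoxycyclohex-2-en-1-one (racemic)
Conditions: TBSCl, imidazole, DMF, rt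
Reagents that add atoms: tert-butyldimethylsilyl chloride, CC(C)(C)[Si](C)(C)Cl
Why: Standard imidazole-promoted silylation of a secondary alcohol keeps the future C7 oxygen as an sp3 carbinol ether so that ring A cannot aromatise.

Step 4
Reactants: 4 5-(tert-butyldimethylsilyloxy)-3-methoxycyclohex-2-en-1-one
Product: 5 2-bromo-5-(tert-butyldimethylsilyloxy)-3-methoxycyclohex-2-en-1-one (racemic)
Conditions: NBS (1.05 equiv), CH2Cl2, 0 °C → rt, dark
Reagents that add atoms: N-bromosuccinimide, O=C1CCC(=O)N1Br
Why: Electrophilic α-bromination of a vinylogous ester, a reaction known for 3-alkoxycyclohex-2-enones, takes place at the nucleophilic C2 and is done before geranyl is present so that no other alkene competes.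

Step 5
Reactants: 5 2-bromo-5-(tert-butyldimethylsilyloxy)-3-methoxycyclohex-2-en-1-one; 6 geranyl bromide
Product: 8 2-bromo-5-(tert-butyldimethylsilyloxy)-6-geranyl-3-methoxycyclohex-2-en-1-one (racemic; mainly 5,6-trans), via lithium enolate 7 (not isolated)
Conditions: LiN(iPr)2 (1.1 equiv), THF, −78 °C; then 6 (1.3 equiv), DMPU, −78 → −40 °C
Reagents that add atoms: none
Why: Stork–Danheiser α′-alkylation, in which kinetic deprotonation can only occur at C6 (C2 carries bromine and C4 is the slower vinylogous site) and the cross-conjugated enolate 7 is captured by the reactive allylic bromide by SN2 displacement at low temperature before silyloxide β-elimination can set in; geranyl should enter anti to the silyloxy group, but both centres are erased later.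

Step 6
Reactants: 8 2-bromo-5-(tert-butyldimethylsilyloxy)-6-geranyl-3-methoxycyclohex-2-en-1-one
Product: 10 2-acetyl-5-(tert-butyldimethylsilyloxy)-6-geranyl-3-methoxycyclohex-2-en-1-one, via ethoxyvinyl enone 9 (not isolated)
Conditions: tributyl(1-ethoxyvinyl)stannane (1.5 equiv), Pd(PPh3)4 (5 mol %), CuI (10 mol %), PhMe, 90 °C; then oxalic acid (0.5 M aq.), THF, 0 °C
Reagents that add atoms: tributyl(1-ethoxyvinyl)stannane, CCCC[Sn](CCCC)(CCCC)C(=C)OCC; water, O
Why: Stille coupling (oxidative addition of zerovalent palladium into the electron-poor C2–Br bond, then transmetalation with the acetyl-anion equivalent) followed by mild acid hydrolysis of the simple enol ether, which should be far faster than hydrolysis of the doubly activated vinylogous ester or the silyl ether.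

Step 7
Reactants: 10 2-acetyl-5-(tert-butyldimethylsilyloxy)-6-geranyl-3-methoxycyclohex-2-en-1-one
Product: 11 5-(tert-butyldimethylsilyloxy)-6-geranyl-3-methoxy-2-[1-(trimethylsilyloxy)vinyl]cyclohex-2-en-1-one
Conditions: TMSOTf (1.3 equiv), Et3N (2 equiv), Et2O, 0 °C; pentane, filtration, used crude
Reagents that add atoms: trimethylsilyl trifluoromethanesulfonate, C[Si](C)(C)OS(=O)(=O)C(F)(F)F
Why: Soft enolisation (silyl triflate and amine), the way 1-alkoxy-3-silyloxy dienes are made from β-alkoxy enones, should silylate only the acetyl group because its methyl is the one unhindered acidic site (C6–H is tertiary and flanked by two substituents).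

Step 8
Reactants: 12 3,4-dihydroxy-5-methoxybenzaldehyde
Product: 13 3-methoxy-4,5-bis(methoxymethoxy)benzaldehyde
Conditions: MOMCl (2.5 equiv), iPr2NEt (3 equiv), CH2Cl2, 0 °C → rt
Reagents that add atoms: chloromethyl methyl ether, COCCl
Why: O-alkylation of both phenols with the chloromethyl ether (acetal protection) masks the catechol against the Lewis acid and the later oxidation while leaving the aldehyde free.

Step 9
Reactants: 11 5-(tert-butyldimethylsilyloxy)-6-geranyl-3-methoxy-2-[1-(trimethylsilyloxy)vinyl]cyclohex-2-en-1-one; 13 3-methoxy-4,5-bis(methoxymethoxy)benzaldehyde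
Product: 15 (2S)-7-(tert-butyldimethylsilyloxy)-6-geranyl-2-[3-methoxy-4,5-bis(methoxymethoxy)phenyl]-2,3,7,8-tetrahydro-6H-chromene-4,5-dione (mixture of C6/C7 stereoisomers), via silyl aldol adduct 14 (not isolated)
Conditions: Ti(OiPr)4 (20 mol %), (S)-BINOL (40 mol %), 4 Å MS, CF3CO2H (cat.), Et2O, −20 → 0 °C, 11 (1.5 equiv); then CF3CO2H (cat.), CH2Cl2, 0 °C; aq. NaHCO3
Reagents that add atoms: none
Why: The BINOL–titanium Lewis acid binds the aldehyde of 13 and the unsubstituted CH2 terminus of the exocyclic silyl enol ether of 11 adds to its Si face, forming C2–C3 and, after silyl transfer to the aldolate, adduct 14; acid then frees the benzylic hydroxyl, which adds to C8a (the methoxy-bearing β-carbon of the doubly activated enone) and expels methanol, forming O1–C8a. The closest known reaction type is the BINOL–titanium-catalysed formal hetero-Diels–Alder reaction (Mukaiyama aldol, then acid cyclisation) of 1-methoxy-3-silyloxy-1,3-dienes with aryl aldehydes to 2-aryl-2,3-dihydropyran-4-ones; diene 11 is a fully substituted, acyl-bearing member of that class, so its rate and selectivity are the open points. Ring C closes by a 6-endo-trig oxa-Michael addition–elimination. C2 is set by the catalyst alone, with (S)-BINOL proposed for Si-face delivery and (R)-BINOL to be used instead if a first run shows the opposite sense, while the racemic ring A centres lie five bonds from the reacting carbon and should not interfere. The step needs O1 to bond to the ring carbon remote from geranyl, and this is secured because only C8a carries a leaving group (the other ring carbonyl can only form a reversible hemiketal) and neither the methyl group nor the exocyclic silyl group can migrate between oxygens. Base is excluded so that neither E1cB loss of the C7 silyloxy group nor retro-oxa-Michael opening of ring C, which would erode C2, can occur.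

Step 10
Reactants: 15 (2S)-7-(tert-butyldimethylsilyloxy)-6-geranyl-2-[3-methoxy-4,5-bis(methoxymethoxy)phenyl]-2,3,7,8-tetrahydro-6H-chromene-4,5-dione
Product: 16 (2S)-6-geranyl-7-hydroxy-2-[3-methoxy-4,5-bis(methoxymethoxy)phenyl]-2,3,7,8-tetrahydro-6H-chromene-4,5-dione (mixture of C6/C7 stereoisomers)
Conditions: HF·pyridine, pyridine, THF, 0 °C → rt
Reagents that add atoms: none
Why: Fluoride desilylation under buffered, weakly acidic conditions cleaves the secondary silyl ether while avoiding the basic fluoride sources that would cause β-elimination of the C7 oxygen or open ring C; the MOM ethers and alkenes are inert.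

Step 11
Reactants: 16 (2S)-6-geranyl-7-hydroxy-2-[3-methoxy-4,5-bis(methoxymethoxy)phenyl]-2,3,7,8-tetrahydro-6H-chromene-4,5-dione
Product: 18 (2S)-6-geranyl-5,7-dihydroxy-2-[3-methoxy-4,5-bis(methoxymethoxy)phenyl]chroman-4-one, via chromanetrione 17 (not isolated)
Conditions: Dess–Martin periodinane (1.2 equiv), pyridine (3 equiv), CH2Cl2, 0 °C → rt; aq. Na2S2O3
Reagents that add atoms: none
Why: Dess–Martin oxidation of a β-hydroxy ketone to the 1,3-diketone gives trione 17, the keto tautomer of an acylphloroglucinol, which should enolise spontaneously at C6–H and C8–H to the aromatic ring A, converging all ring A stereoisomers without touching C2.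

Step 12
Reactants: 18 (2S)-6-geranyl-5,7-dihydroxy-2-[3-methoxy-4,5-bis(methoxymethoxy)phenyl]chroman-4-one
Product: 19 (2S)-2-(3,4-dihydroxy-5-methoxyphenyl)-6-geranyl-5,7-dihydroxychroman-4-one (CNP0110161.1)
Conditions: HCl (1 M in MeOH/H2O 9:1), rt → 40 °C
Reagents that add atoms: none
Why: Acid-catalysed transacetalisation with methanol removes both MOM groups under conditions of the kind commonly used for prenylated flavanones, mild enough to leave the geranyl alkenes and the acid-stable C2 centre unchanged.

**Compound list**

1 | phloroglucinol | Oc1cc(O)cc(O)c1 | starting material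
2 | 5-hydroxycyclohexane-1,3-dione (dihydrophloroglucinol) | O=C1CC(O)CC(=O)C1 | intermediate
3 | 5-hydroxy-3-methoxycyclohex-2-en-1-one (racemic) | COC1=CC(=O)CC(O)C1 | intermediate
4 | 5-(tert-butyldimethylsilyloxy)-3-methoxycyclohex-2-en-1-one (racemic) | COC1=CC(=O)CC(O[Si](C)(C)C(C)(C)C)C1 | intermediate
5 | 2-bromo-5-(tert-butyldimethylsilyloxy)-3-methoxycyclohex-2-en-1-one (racemic) | COC1=C(Br)C(=O)CC(O[Si](C)(C)C(C)(C)C)C1 | intermediate
6 | geranyl bromide, (2E)-1-bromo-3,7-dimethylocta-2,6-diene | BrC/C=C(\C)CCC=C(C)C | starting material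
7 | lithium 6-bromo-3-(tert-butyldimethylsilyloxy)-5-methoxycyclohexa-1,5-dien-1-olate (kinetic enolate of 5, not isolated) | COC1=C(Br)C(O[Li])=CC(O[Si](C)(C)C(C)(C)C)C1 | intermediate
8 | 2-bromo-5-(tert-butyldimethylsilyloxy)-6-geranyl-3-methoxycyclohex-2-en-1-one (racemic, mainly 5,6-trans) | COC1=C(Br)C(=O)C(C/C=C(\C)CCC=C(C)C)C(O[Si](C)(C)C(C)(C)C)C1 | intermediate
9 | 5-(tert-butyldimethylsilyloxy)-2-(1-ethoxyvinyl)-6-geranyl-3-methoxycyclohex-2-en-1-one (not isolated) | CCOC(=C)C1=C(OC)CC(O[Si](C)(C)C(C)(C)C)C(C/C=C(\C)CCC=C(C)C)C1=O | intermediate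
10 | 2-acetyl-5-(tert-butyldimethylsilyloxy)-6-geranyl-3-methoxycyclohex-2-en-1-one | CC(=O)C1=C(OC)CC(O[Si](C)(C)C(C)(C)C)C(C/C=C(\C)CCC=C(C)C)C1=O | intermediate
11 | 5-(tert-butyldimethylsilyloxy)-6-geranyl-3-methoxy-2-[1-(trimethylsilyloxy)vinyl]cyclohex-2-en-1-one | C=C(O[Si](C)(C)C)C1=C(OC)CC(O[Si](C)(C)C(C)(C)C)C(C/C=C(\C)CCC=C(C)C)C1=O | intermediate
12 | 3,4-dihydroxy-5-methoxybenzaldehyde | COc1cc(C=O)cc(O)c1O | starting material
13 | 3-methoxy-4,5-bis(methoxymethoxy)benzaldehyde | COc1cc(C=O)cc(OCOC)c1OCOC | intermediate
14 | (S)-configured Mukaiyama aldol adduct, benzylic trimethylsilyl ether (not isolated) | COc1cc([C@@H](O[Si](C)(C)C)CC(=O)C2=C(OC)CC(O[Si](C)(C)C(C)(C)C)C(C/C=C(\C)CCC=C(C)C)C2=O)cc(OCOC)c1OCOC | intermediate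
15 | (2S)-7-(tert-butyldimethylsilyloxy)-6-geranyl-2-[3-methoxy-4,5-bis(methoxymethoxy)phenyl]-2,3,7,8-tetrahydro-6H-chromene-4,5-dione | COc1cc([C@@H]2CC(=O)C3=C(CC(O[Si](C)(C)C(C)(C)C)C(C/C=C(\C)CCC=C(C)C)C3=O)O2)cc(OCOC)c1OCOC | intermediate
16 | (2S)-6-geranyl-7-hydroxy-2-[3-methoxy-4,5-bis(methoxymethoxy)phenyl]-2,3,7,8-tetrahydro-6H-chromene-4,5-dione | COc1cc([C@@H]2CC(=O)C3=C(CC(O)C(C/C=C(\C)CCC=C(C)C)C3=O)O2)cc(OCOC)c1OCOC | intermediate
17 | (2S)-6-geranyl-2-[3-methoxy-4,5-bis(methoxymethoxy)phenyl]-2,3-dihydro-4H-chromene-4,5,7(6H,8H)-trione (not isolated) | COc1cc([C@@H]2CC(=O)C3=C(CC(=O)C(C/C=C(\C)CCC=C(C)C)C3=O)O2)cc(OCOC)c1OCOC | intermediate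
18 | (2S)-6-geranyl-5,7-dihydroxy-2-[3-methoxy-4,5-bis(methoxymethoxy)phenyl]chroman-4-one | COc1cc([C@@H]2CC(=O)c3c(cc(O)c(C/C=C(\C)CCC=C(C)C)c3O)O2)cc(OCOC)c1OCOC | intermediate
19 | (2S)-2-(3,4-dihydroxy-5-methoxyphenyl)-6-geranyl-5,7-dihydroxychroman-4-one (CNP0110161.1) | COc1cc([C@@H]2CC(=O)c3c(cc(O)c(C/C=C(\C)CCC=C(C)C)c3O)O2)cc(O)c1O | target

Total step count: 12
Longest linear sequence: 11 steps (steps 1–7 and 9–12); step 8 prepares the aldehyde separately.

**Steps most likely to fail**

Step 9. The C–C bond formation may stall: the nucleophile is a twisted silyl enol ether next to an acyl group, the aldehyde is electron-rich, and the 1,3-dicarbonyl unit of the product can tie up the titanium. Facial discrimination with this untested diene may also be poor. The fallback sets out from ketone 10 (diene 11 is bypassed) and aldehyde 13 and comes back at 15. Ketone 10 is enolised with (+)-Ipc2BCl and Et3N in Et2O (−78 → 0 °C) to the diisopinocampheylboron enolate F1. This adds to 13 at −78 °C through a closed six-membered transition state (reagent-controlled boron aldol of a methyl ketone), and a non-oxidative work-up gives the (S)-β-hydroxy ketone F2. PPTS in CH2Cl2 then closes ring C by the same 6-endo addition–elimination with loss of methanol to give 15. The (+)-reagent is tried first, and its mirror image is used if a model run shows Re-face addition.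

Step 5. Silyloxide may be lost from enolate 7 by β-elimination with irreversible aromatisation, or enolate equilibration may lead to γ- or double alkylation. The fallback sets out from 3 and comes back at 8. Alcohol 3 is brominated with NBS as in step 4 to 2-bromo-5-hydroxy-3-methoxycyclohex-2-en-1-one F3. LiN(iPr)2 (2.2 equiv, THF/DMPU, −78 °C) converts it into the dilithium alkoxide–enolate F4, in which the β-oxygen is an alkoxide and cannot leave. This is alkylated on carbon by 6 (dianion alkylation of a β-hydroxy carbonyl compound, Fráter–Seebach type) to 2-bromo-6-geranyl-5-hydroxy-3-methoxycyclohex-2-en-1-one F5. TBSCl and imidazole then give 8.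

Step 10. Cleavage of the hindered secondary silyl ether may be slow, and during the long acid exposure ring C can open and reclose (erosion at C2) or the freed β-hydroxy ketone can dehydrate towards the aromatic 7-deoxy ring. The fallback sets out from 10 and comes back at 16, moving the fluoride step to a stage with no C2 centre. Ketone 10 is desilylated with HF·pyridine to 2-acetyl-6-geranyl-5-hydroxy-3-methoxycyclohex-2-en-1-one F6. TMSOTf (2.5 equiv) and Et3N silylate both the alcohol and the acetyl group to give the bis(trimethylsilyl) diene F7. Under the catalyst of step 9 this adds to 13 to give the bis(trimethylsilyl) aldol adduct F8 (not isolated), and the acid that closes ring C also removes the labile secondary trimethylsilyl ether, giving 16 directly.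

**Further compounds**

F1 | step 9 | diisopinocampheylboron enolate of ketone 10, (+)-Ipc series | C=C(OB([C@H]1C[C@H]2C[C@H](C2(C)C)[C@@H]1C)[C@H]1C[C@H]2C[C@H](C2(C)C)[C@@H]1C)C1=C(OC)CC(O[Si](C)(C)C(C)(C)C)C(C/C=C(\C)CCC=C(C)C)C1=O
F2 | step 9 | 5-(tert-butyldimethylsilyloxy)-6-geranyl-2-{(3S)-3-hydroxy-3-[3-methoxy-4,5-bis(methoxymethoxy)phenyl]propanoyl}-3-methoxycyclohex-2-en-1-one | COc1cc([C@@H](O)CC(=O)C2=C(OC)CC(O[Si](C)(C)C(C)(C)C)C(C/C=C(\C)CCC=C(C)C)C2=O)cc(OCOC)c1OCOC
F3 | step 5 | 2-bromo-5-hydroxy-3-methoxycyclohex-2-en-1-one (racemic) | COC1=C(Br)C(=O)CC(O)C1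
F4 | step 5 | dilithium alkoxide–enolate of F3 (not isolated) | COC1=C(Br)C(O[Li])=CC(O[Li])C1
F5 | step 5 | 2-bromo-6-geranyl-5-hydroxy-3-methoxycyclohex-2-en-1-one (racemic, mainly 5,6-trans) | COC1=C(Br)C(=O)C(C/C=C(\C)CCC=C(C)C)C(O)C1
F6 | step 10 | 2-acetyl-6-geranyl-5-hydroxy-3-methoxycyclohex-2-en-1-one | CC(=O)C1=C(OC)CC(O)C(C/C=C(\C)CCC=C(C)C)C1=O
F7 | step 10 | 6-geranyl-3-methoxy-5-(trimethylsilyloxy)-2-[1-(trimethylsilyloxy)vinyl]cyclohex-2-en-1-one | C=C(O[Si](C)(C)C)C1=C(OC)CC(O[Si](C)(C)C)C(C/C=C(\C)CCC=C(C)C)C1=O
F8 | step 10 | (S)-configured aldol adduct with benzylic and ring trimethylsilyl ethers (not isolated) | COc1cc([C@@H](O[Si](C)(C)C)CC(=O)C2=C(OC)CC(O[Si](C)(C)C)C(C/C=C(\C)CCC=C(C)C)C2=O)cc(OCOC)c1OCOC
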